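**Assumptions:** Isoprene, methyl vinyl ketone and 4-methylpent-3-en-1-ol are commercial. Reagents and catalysts are not numbered. The C8-OAc and C7 tertiary-OH configurations are set together in the pinacol step.

## Retrosynthetic overview
1. Acetylcaespitol comes from a 6-endo bromoetherification of the tertiary C7-OH onto a prenyl alkene. This closes the tetrahydropyran, places Br at C10, and is the last ring formed.
2. The C8-acetoxy/C7-tertiary-alcohol array comes from a ketyl-radical (SmI2) cross-pinacol coupling, which forms the C7–C8 bond. The partners are a bromochlorocyclohexyl methyl ketone and 4-methylpent-3-enal.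
3. The bromochloro ring comes from Markovnikov anti-bromochlorination of 4-acetyl-1-methylcyclohexene, done early on the simple ketone.
4. That cyclohexene comes from an enantioselective Diels–Alder reaction of isoprene and methyl vinyl ketone. The cyclohexane is formed first and the tetrahydropyran last.

## Route

**Step 1**
Reactants: 1 isoprene; 2 methyl vinyl ketone
Product: 3 (R)-1-(4-methylcyclohex-3-en-1-yl)ethan-1-one
Conditions: cat. chiral oxazaborolidinium triflimide (10 mol %), CH2Cl2, −78 → −40 °C; MVK added slowly
Reagents that add atoms: none
Why: Lewis-acid Diels–Alder gives the "para" (1,4) regioisomer, because isoprene C1 has the largest HOMO coefficient and bonds to the MVK β-carbon. Proposed new method: the catalyst binds MVK s-cis and its aryl group shields one enone face, so isoprene adds endo to the other face and sets C1 as (R). The closest known reaction is oxazaborolidinium-catalysed Diels–Alder of α-substituted acroleins with isoprene; the catalyst enantiomer is chosen to give (R).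

**Step 2**
Reactants: 3
Product: 4 1-[(1R,3R,4R)-3-bromo-4-chloro-4-methylcyclohexyl]ethan-1-one
Conditions: NBS (1.1 equiv), Et4NCl (4 equiv, anhydrous), CH2Cl2/MeCN 4:1, −30 °C, dark; then separate diastereomers by chromatography/HPLC
Reagents that add atoms: NBS, BrN1C(=O)CCC1=O (supplies Br); tetraethylammonium chloride, CC[N+](CC)(CC)CC.[Cl-] (supplies Cl)
Why: This is halonium-mediated anti-bromochlorination. Bromonium forms on the trisubstituted alkene and chloride opens it at the tertiary carbon (Markovnikov, anti), giving trans Br/Cl. The acetyl group at C1 (C1' in the target numbering) is remote and gives little facial bias. The wanted isomer (Br cis and Cl trans to acetyl) is probably the minor one, ~1:1 to 1:2, so it is separated here on the simple ketone.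

**Step 3**
Reactants: 5 4-methylpent-3-en-1-ol
Product: 6 4-methylpent-3-enal
Conditions: Dess–Martin periodinane (1.2 equiv), NaHCO3, CH2Cl2, 0 °C → rt, 1 h; use crude immediately
Reagents that add atoms: none
Why: Buffered Dess–Martin oxidation of a primary alcohol avoids isomerisation of the β,γ-alkene into conjugation. No stereocentre is involved.

**Step 4 (key radical step)**
Reactants: 4 bromochloro ketone (1.0 equiv); 6 aldehyde (2.0 equiv)
Product: 7 (2S,3S)-2-[(1R,3R,4R)-3-bromo-4-chloro-4-methylcyclohexyl]-6-methylhept-5-ene-2,3-diol
Conditions: SmI2 (4.5 equiv), THF, −40 → 0 °C, no HMPA; aldehyde 6 added by syringe pump over 3 h to ketone 4 and SmI2; quench with sat. aq. NaHCO3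
Reagents that add atoms: none (SmI2 is only the reductant)
Why: In this SmI2 cross-pinacol coupling the aldehyde is reduced first to a ketyl radical anion. It adds to the Sm(III)-bound methyl ketone and forms the C7–C8 bond. The chelated O–Sm–O gauche transition state, with the cyclohexyl and homoprenyl groups anti, gives the dl relationship, which is the (7S,8S) relative configuration needed. C1' (the ring carbon bearing the side chain) controls C7 only weakly, so the (7R,8R) epimer forms about equally and is separated. Slow aldehyde addition and excess aldehyde suppress aldehyde homodimerisation. The secondary bromide and tertiary chloride should survive because there is no HMPA and the temperature is low.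

**Step 5**
Reactants: 7
Product: 8 (2S,3S)-2-[(1R,3R,4R)-3-bromo-4-chloro-4-methylcyclohexyl]-2-hydroxy-6-methylhept-5-en-3-yl acetate
Conditions: Ac2O (1.5 equiv), pyridine (5 equiv), DMAP (0.1 equiv), CH2Cl2, 0 °C
Reagents that add atoms: acetic anhydride, CC(=O)OC(C)=O
Why: Chemoselective acylation of the secondary C3-OH, with the hindered tertiary alcohol untouched, is standard. It also blocks a competing 5-endo cyclisation from the secondary OH in the next step. No stereocentre is affected.

**Step 6**
Reactants: 8
Product: 9 acetylcaespitol, (2S,3S,5S)-5-bromo-2-[(1R,3R,4R)-3-bromo-4-chloro-4-methylcyclohexyl]-2,6,6-trimethyloxan-3-yl acetate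
Conditions: NBS (1.1 equiv), solid NaHCO3, CH2Cl2/MeNO2 3:1, −20 → 0 °C, dark
Reagents that add atoms: NBS, BrN1C(=O)CCC1=O (supplies the C10 Br)
Why: This is bromonium-induced 6-endo etherification. The tertiary C7-OH attacks the tertiary alkene terminus C11 anti to Br, which closes the 2,2,6,6-substituted tetrahydropyran. The C10 configuration is set by the chair-like transition state with the large cyclohexyl group equatorial; the C10 epimer would need a 1,3-diaxial Br/OAc clash. C11 carries two identical methyls, so it is not a stereocentre.

## Final checks
- **Target match:** 9 has the 2,2-dimethyl-3-bromo-5-acetoxy-6-methyl-oxane fused to the 3-bromo-4-chloro-4-methylcyclohexyl group, with 17 C, C17H27Br2ClO3. Its SMILES is the given target.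
- **Atom balance:**
  - 1 + 2 → 3, C9H14O.
  - 3 + BrCl → 4, C9H14BrClO.
  - 4 + 6 + 2H → 7, C15H26BrClO2.
  - 7 + Ac − H → 8, C17H28BrClO3.
  - 8 + Br+ − H+ → 9, C17H27Br2ClO3.
- **Functional-group survival:** The tertiary chloride and secondary bromide are inert to steps 3, 5 and 6. SmI2 in step 4 is the only worry, and it is handled by no HMPA and low temperature. No alkene remains after step 2 except the prenyl alkene, which is consumed in step 6.
- **Stereocentres:**
  - C1' is set in step 1.
  - C4' and C5' are set in step 2 (anti addition) and separated.
  - C7 and C8 are set in step 4.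
  - C10 is set in step 6.
  - None is touched later.

## Compound list
1 | isoprene | CC(=C)C=C | starting material
2 | methyl vinyl ketone | C=CC(C)=O | starting material
3 | (R)-1-(4-methylcyclohex-3-en-1-yl)ethan-1-one | CC(=O)[C@@H]1CCC(C)=CC1 | intermediate
4 | 1-[(1R,3R,4R)-3-bromo-4-chloro-4-methylcyclohexyl]ethan-1-one | CC(=O)[C@@H]1CC[C@@](C)(Cl)[C@H](Br)C1 | intermediate
5 | 4-methylpent-3-en-1-ol | CC(C)=CCCO | starting material
6 | 4-methylpent-3-enal | CC(C)=CCC=O | intermediate
7 | (2S,3S)-2-[(1R,3R,4R)-3-bromo-4-chloro-4-methylcyclohexyl]-6-methylhept-5-ene-2,3-diol | CC(C)=CC[C@H](O)[C@@](C)(O)[C@@H]1CC[C@@](C)(Cl)[C@H](Br)C1 | intermediate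
8 | (2S,3S)-2-[(1R,3R,4R)-3-bromo-4-chloro-4-methylcyclohexyl]-2-hydroxy-6-methylhept-5-en-3-yl acetate | CC(=O)O[C@@H](CC=C(C)C)[C@@](C)(O)[C@@H]1CC[C@@](C)(Cl)[C@H](Br)C1 | intermediate
9 | acetylcaespitol | CC(=O)O[C@H]1C[C@H](Br)C(C)(C)O[C@@]1(C)[C@@H]1CC[C@@](C)(Cl)[C@H](Br)C1 | target

**Total steps:** 6. **Longest linear sequence:** 5 (steps 1, 2, 4, 5, 6).

## Three steps most likely to fail
1. **Step 4 (cross-pinacol).** Aldehyde homocoupling, an unselective C7 epimer mixture, or reduction of the C–Br bond could all occur. Fallback: a polar route. Convert aldehyde 6 to the α-MOM-oxy stannane (Bu3SnLi, then MOMCl), transmetalate with BuLi, add the resulting α-alkoxyorganolithium to ketone 4 under chelation control, then remove the MOM group.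
2. **Step 6 (bromoetherification).** Risks are acetoxonium participation, a C10 epimer, or failure of the hindered tertiary-OH 6-endo closure. Fallback: epoxidise the prenyl alkene, cyclise by acid-promoted 6-endo opening with the tertiary OH to give the C10 alcohol, then convert it to bromide by Appel reaction (PPh3/CBr4) with inversion, choosing the epoxide diastereomer that gives 10S.
3. **Step 1 (enantioselective Diels–Alder).** The enantioselectivity with simple MVK is unproven. Fallback: racemic Diels–Alder of isoprene and acrylic acid, resolve 4-methylcyclohex-3-ene-1-carboxylic acid with a chiral amine, then add 2 equiv MeLi to give (R)-3.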